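## Retrosynthetic overview

- Numbering: indane C1 carries the 4-hydroxybenzoyl group (ring D on the ketone carbon), C2 the 4-hydroxyphenyl ring B and C3 the 3,5-dihydroxyphenyl ring C; C3a and C7a are the fusion carbons of resorcinol ring A; all three substituents lie on one face.
- Feature used: rings B and C are cis on neighbouring C2 and C3, C3 is benzylic to ring A and C3a has no hydrogen. Syn addition of an aryl–palladium unit across a C2=C3 indene bond therefore leaves palladium on C3 with no syn β-hydrogen, free to take a second aryl group with retention.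
- Disconnections: debenzylation; C1 epimerisation by kinetic protonation of the ketone enolate; ketone from a C1 aldehyde and a ring D Grignard reagent; aldehyde from a nitromethyl group (Nef); the C2–ring B and C3–ring C bonds from one palladium-catalysed three-component diarylation of a 1-(nitromethyl)indene.
- The indene comes from acid cyclodehydration of an (S)-3-aryl-4-nitrobutanal, made by enamine-catalysed Michael addition of acetaldehyde to the nitrostyrene of 3,5-bis(benzyloxy)benzaldehyde (Henry condensation).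
- Ring order: ring A is bought in; the five-membered ring closes in step 3; rings B and C are attached in step 5 and ring D in step 7; the C1 centre from step 2 steers C2 and C3 and is inverted in step 9.

Key step: step 5

Assumption: the SMILES is read as the all-cis indane (1R,2R,3R), with the C1 aroyl group, ring B and ring C on one face; compounds 10 and 14 are taken as purchased reagents.

## Route

Step 1
Reactants: 1 3,5-bis(benzyloxy)benzaldehyde; 2 nitromethane
Product: 3 (E)-1,3-bis(benzyloxy)-5-(2-nitroethenyl)benzene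
Conditions: NH4OAc, AcOH, 2 (excess), 90 °C
Reagents that add atoms: none
Why: Henry (nitroaldol) condensation with dehydration in the same pot should give the conjugated nitroalkene as its more stable E isomer.

Step 2
Reactants: 3 (E)-1,3-bis(benzyloxy)-5-(2-nitroethenyl)benzene; 4 acetaldehyde
Product: 5 (3S)-3-[3,5-bis(benzyloxy)phenyl]-4-nitrobutanal
Conditions: (S)-2-[diphenyl(trimethylsilyloxy)methyl]pyrrolidine (10 mol%), 4 (10 equiv), 1,4-dioxane, rt
Reagents that add atoms: none
Why: Enamine-catalysed asymmetric Michael addition of acetaldehyde to a nitroalkene, in which the diphenyl(silyloxy)methyl group of the (S)-catalyst shields one enamine face so that one face of the nitroalkene is attacked and the benzylic centre (future C1) is set as S.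

Step 3
Reactants: 5 (3S)-3-[3,5-bis(benzyloxy)phenyl]-4-nitrobutanal
Product: 7 (1S)-4,6-bis(benzyloxy)-1-(nitromethyl)-1H-indene, via indanol 6 (not isolated)
Conditions: TsOH·H2O (10 mol%), CH2Cl2 (0.02 M), 4 Å MS, 0 °C to rt; aq NaHCO3 quench
Reagents that add atoms: none
Why: Intramolecular Friedel–Crafts hydroxyalkylation followed by dehydration (cyclodehydration), in which the ring A carbon ortho to one and para to the other benzyloxy group attacks the protonated aldehyde and the resulting electron-rich benzylic alcohol 6 loses water to the C2=C3 alkene, while C1 is untouched because no base is present to move the double bond.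

Step 4
Reactants: 8 4-(benzyloxy)aniline
Product: 9 4-(benzyloxy)benzenediazonium tetrafluoroborate
Conditions: NaNO2, 48% aq HBF4, EtOH/H2O, 0 °C; precipitate washed with cold Et2O
Reagents that add atoms: sodium nitrite, [Na+].[O-]N=O; tetrafluoroboric acid, [H+].F[B-](F)(F)F
Why: Diazotisation of a primary arylamine, from which the tetrafluoroborate salt should precipitate in storable form.

Step 5
Reactants: 7 (1S)-4,6-bis(benzyloxy)-1-(nitromethyl)-1H-indene; 9 4-(benzyloxy)benzenediazonium tetrafluoroborate; 10 3,5-bis(benzyloxy)phenylboronic acid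
Product: 11 (1S,2R,3R)-4,6-bis(benzyloxy)-3-[3,5-bis(benzyloxy)phenyl]-2-[4-(benzyloxy)phenyl]-1-(nitromethyl)-2,3-dihydro-1H-indene (rings B and C cis, nitromethyl trans to both)
Conditions: Pd2(dba)3 (5 mol%), NaHCO3 (2 equiv), 10 (2.5 equiv), 9 (2 equiv, added in portions), tert-amyl alcohol/THF, rt, Ar
Reagents that add atoms: none
Why: Oxidative addition of 9 to zerovalent palladium with loss of N2 gives a cationic aryl–palladium species (divalent palladium) that binds the electron-rich C2=C3 bond of 7 on the face away from the C1 nitromethyl group and inserts syn, ring B going to C2 and palladium to benzylic C3, where ring A holds it as an η3-benzyl complex; the C2 hydrogen is then anti to palladium and C3a has none, so β-hydride elimination has no syn hydrogen, and transmetalation with 10 followed by C–C reductive elimination with retention puts ring C on C3 on the face of ring B. The closest known reaction type is the three-component Heck–Matsuda/Suzuki–Miyaura vicinal diarylation of conjugated alkenes through π-allyl or π-benzyl palladium intermediates, together with the Heck arylation of indenes, which places palladium on the same benzylic carbon. No ring is closed; the step forms the C2–ring B and C3–ring C bonds on the preformed indene. The C2 stereocentre is controlled by the C1 substituent, which blocks one alkene face, and the C3 stereocentre by the syn course of insertion and the retentive reductive elimination, which tie it to C2. The step needs regioselectivity (benzylic stabilisation at C3 and crowding of C3 by the C4 benzyloxy group send ring B to C2), facial selectivity (C1 substituent), cis selectivity (syn mechanism) and chemoselectivity over direct coupling of 9 with 10 (portionwise addition of 9, excess of both partners); NaHCO3 only takes up the acid and is too weak to deprotonate C1–H or the nitro group.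

Step 6
Reactants: 11 (1S,2R,3R)-4,6-bis(benzyloxy)-3-[3,5-bis(benzyloxy)phenyl]-2-[4-(benzyloxy)phenyl]-1-(nitromethyl)-2,3-dihydro-1H-indene
Product: 13 (1S,2R,3R)-4,6-bis(benzyloxy)-3-[3,5-bis(benzyloxy)phenyl]-2-[4-(benzyloxy)phenyl]-2,3-dihydro-1H-indene-1-carbaldehyde, via potassium nitronate 12 (not isolated)
Conditions: KOH (1.1 equiv), MeOH/THF, 0 °C; then KMnO4 (0.7 equiv), MgSO4, H2O, 0 °C, 15 min
Reagents that add atoms: potassium permanganate, [K+].[O-][Mn](=O)(=O)=O (carbonyl oxygen of 13); potassium hydroxide, [K+].[OH-] (potassium of 12)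
Why: Oxidative Nef reaction, in which permanganate cleaves the nitronate C=N bond to the aldehyde under MgSO4 buffering, and C1, now α to the aldehyde, already has the more stable arrangement trans to ring B.

Step 7
Reactants: 13 (1S,2R,3R)-4,6-bis(benzyloxy)-3-[3,5-bis(benzyloxy)phenyl]-2-[4-(benzyloxy)phenyl]-2,3-dihydro-1H-indene-1-carbaldehyde; 14 4-(benzyloxy)phenylmagnesium bromide
Product: 15 [(1S,2R,3R)-4,6-bis(benzyloxy)-3-[3,5-bis(benzyloxy)phenyl]-2-[4-(benzyloxy)phenyl]-2,3-dihydro-1H-inden-1-yl][4-(benzyloxy)phenyl]methanol (both carbinol epimers)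
Conditions: 14 (1.5 equiv), THF, −78 °C to 0 °C; aq NH4Cl
Reagents that add atoms: none
Why: Grignard 1,2-addition to the aldehyde, favoured over enolisation at low temperature, gives a carbinol whose new centre is removed in the next step.

Step 8
Reactants: 15 [(1S,2R,3R)-4,6-bis(benzyloxy)-3-[3,5-bis(benzyloxy)phenyl]-2-[4-(benzyloxy)phenyl]-2,3-dihydro-1H-inden-1-yl][4-(benzyloxy)phenyl]methanol
Product: 16 [(1S,2R,3R)-4,6-bis(benzyloxy)-3-[3,5-bis(benzyloxy)phenyl]-2-[4-(benzyloxy)phenyl]-2,3-dihydro-1H-inden-1-yl][4-(benzyloxy)phenyl]methanone (aroyl group trans to ring B)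
Conditions: Dess–Martin periodinane, CH2Cl2, 0 °C to rt
Reagents that add atoms: none
Why: Dess–Martin oxidation of a secondary benzylic alcohol under near-neutral conditions should give the ketone with C1 in its thermodynamically preferred trans arrangement.

Step 9
Reactants: 16 [(1S,2R,3R)-4,6-bis(benzyloxy)-3-[3,5-bis(benzyloxy)phenyl]-2-[4-(benzyloxy)phenyl]-2,3-dihydro-1H-inden-1-yl][4-(benzyloxy)phenyl]methanone
Product: 18 [(1R,2R,3R)-4,6-bis(benzyloxy)-3-[3,5-bis(benzyloxy)phenyl]-2-[4-(benzyloxy)phenyl]-2,3-dihydro-1H-inden-1-yl][4-(benzyloxy)phenyl]methanone (all-cis), via lithium enolate 17 (not isolated)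
Conditions: LiN(SiMe3)2 (1.2 equiv), THF, −78 °C to 0 °C; recool to −78 °C; AcOH (5 equiv) in THF added fast; cold pH 7 work-up
Reagents that add atoms: lithium bis(trimethylsilyl)amide, [Li+].C[Si](C)(C)[N-][Si](C)(C)C (lithium of 17 only)
Why: Enolisation followed by kinetic protonation, in which the exocyclic enolate is flat at C1, ring B on C2 covers one face, and irreversible proton delivery at −78 °C from the face opposite ring B places hydrogen trans and the aroyl group cis to ring B, so C1 becomes R.

Step 10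
Reactants: 18 [(1R,2R,3R)-4,6-bis(benzyloxy)-3-[3,5-bis(benzyloxy)phenyl]-2-[4-(benzyloxy)phenyl]-2,3-dihydro-1H-inden-1-yl][4-(benzyloxy)phenyl]methanone
Product: 19 (4-hydroxyphenyl)[(1R,2R,3R)-3-(3,5-dihydroxyphenyl)-4,6-dihydroxy-2-(4-hydroxyphenyl)-2,3-dihydro-1H-inden-1-yl]methanone
Conditions: H2 (1 atm), 10% Pd/C, EtOAc/MeOH, rt; stopped after uptake of six equivalents
Reagents that add atoms: none
Why: Catalytic hydrogenolysis of the six aryl benzyl ethers under neutral conditions should leave the electron-rich aryl ketone and the base-sensitive C1 centre untouched.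

## Compound list

1 | 3,5-bis(benzyloxy)benzaldehyde | O=Cc1cc(OCc2ccccc2)cc(OCc2ccccc2)c1 | starting material
2 | nitromethane | C[N+](=O)[O-] | starting material
3 | (E)-1,3-bis(benzyloxy)-5-(2-nitroethenyl)benzene | [O-][N+](=O)/C=C/c1cc(OCc2ccccc2)cc(OCc2ccccc2)c1 | intermediate
4 | acetaldehyde | CC=O | starting material
5 | (3S)-3-[3,5-bis(benzyloxy)phenyl]-4-nitrobutanal | O=CC[C@H](C[N+](=O)[O-])c1cc(OCc2ccccc2)cc(OCc2ccccc2)c1 | intermediate
6 | (3S)-5,7-bis(benzyloxy)-3-(nitromethyl)-2,3-dihydro-1H-inden-1-ol, both carbinol epimers (formed in the flask) | OC1C[C@H](C[N+](=O)[O-])c2cc(OCc3ccccc3)cc(OCc3ccccc3)c12 | intermediate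
7 | (1S)-4,6-bis(benzyloxy)-1-(nitromethyl)-1H-indene | [O-][N+](=O)C[C@@H]1c2cc(OCc3ccccc3)cc(OCc3ccccc3)c2C=C1 | intermediate
8 | 4-(benzyloxy)aniline | Nc1ccc(OCc2ccccc2)cc1 | starting material
9 | 4-(benzyloxy)benzenediazonium tetrafluoroborate | N#[N+]c1ccc(OCc2ccccc2)cc1.F[B-](F)(F)F | intermediate
10 | 3,5-bis(benzyloxy)phenylboronic acid | OB(O)c1cc(OCc2ccccc2)cc(OCc2ccccc2)c1 | starting material
11 | (1S,2R,3R)-4,6-bis(benzyloxy)-3-[3,5-bis(benzyloxy)phenyl]-2-[4-(benzyloxy)phenyl]-1-(nitromethyl)-2,3-dihydro-1H-indene | [O-][N+](=O)C[C@@H]1c2cc(OCc3ccccc3)cc(OCc3ccccc3)c2[C@@H](c2cc(OCc3ccccc3)cc(OCc3ccccc3)c2)[C@H]1c1ccc(OCc2ccccc2)cc1 | intermediate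
12 | potassium nitronate of 11 (formed in the flask) | [K+].[O-][N+]([O-])=C[C@@H]1c2cc(OCc3ccccc3)cc(OCc3ccccc3)c2[C@@H](c2cc(OCc3ccccc3)cc(OCc3ccccc3)c2)[C@H]1c1ccc(OCc2ccccc2)cc1 | intermediate
13 | (1S,2R,3R)-4,6-bis(benzyloxy)-3-[3,5-bis(benzyloxy)phenyl]-2-[4-(benzyloxy)phenyl]-2,3-dihydro-1H-indene-1-carbaldehyde | O=C[C@@H]1c2cc(OCc3ccccc3)cc(OCc3ccccc3)c2[C@@H](c2cc(OCc3ccccc3)cc(OCc3ccccc3)c2)[C@H]1c1ccc(OCc2ccccc2)cc1 | intermediate
14 | 4-(benzyloxy)phenylmagnesium bromide (THF solution) | Br[Mg]c1ccc(OCc2ccccc2)cc1 | starting material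
15 | [(1S,2R,3R)-4,6-bis(benzyloxy)-3-[3,5-bis(benzyloxy)phenyl]-2-[4-(benzyloxy)phenyl]-2,3-dihydro-1H-inden-1-yl][4-(benzyloxy)phenyl]methanol, both carbinol epimers | OC(c1ccc(OCc2ccccc2)cc1)[C@@H]1c2cc(OCc3ccccc3)cc(OCc3ccccc3)c2[C@@H](c2cc(OCc3ccccc3)cc(OCc3ccccc3)c2)[C@H]1c1ccc(OCc2ccccc2)cc1 | intermediate
16 | [(1S,2R,3R)-4,6-bis(benzyloxy)-3-[3,5-bis(benzyloxy)phenyl]-2-[4-(benzyloxy)phenyl]-2,3-dihydro-1H-inden-1-yl][4-(benzyloxy)phenyl]methanone (aroyl trans to ring B) | O=C(c1ccc(OCc2ccccc2)cc1)[C@@H]1c2cc(OCc3ccccc3)cc(OCc3ccccc3)c2[C@@H](c2cc(OCc3ccccc3)cc(OCc3ccccc3)c2)[C@H]1c1ccc(OCc2ccccc2)cc1 | intermediate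
17 | lithium enolate of 16, enolate geometry not defined (formed in the flask) | [Li]OC(c1ccc(OCc2ccccc2)cc1)=C1c2cc(OCc3ccccc3)cc(OCc3ccccc3)c2[C@@H](c2cc(OCc3ccccc3)cc(OCc3ccccc3)c2)[C@H]1c1ccc(OCc2ccccc2)cc1 | intermediate
18 | [(1R,2R,3R)-4,6-bis(benzyloxy)-3-[3,5-bis(benzyloxy)phenyl]-2-[4-(benzyloxy)phenyl]-2,3-dihydro-1H-inden-1-yl][4-(benzyloxy)phenyl]methanone (all-cis) | O=C(c1ccc(OCc2ccccc2)cc1)[C@H]1c2cc(OCc3ccccc3)cc(OCc3ccccc3)c2[C@@H](c2cc(OCc3ccccc3)cc(OCc3ccccc3)c2)[C@H]1c1ccc(OCc2ccccc2)cc1 | intermediate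
19 | (4-hydroxyphenyl)[(1R,2R,3R)-3-(3,5-dihydroxyphenyl)-4,6-dihydroxy-2-(4-hydroxyphenyl)-2,3-dihydro-1H-inden-1-yl]methanone | O=C(c1ccc(O)cc1)[C@H]1c2cc(O)cc(O)c2[C@@H](c2cc(O)cc(O)c2)[C@H]1c1ccc(O)cc1 | target

## Step count and risks

Total step count: 10. Longest linear sequence: 9 steps (steps 1, 2, 3, 5, 6, 7, 8, 9, 10); step 4 is a one-step side branch.

Steps most likely to fail:

**Step 5 (three-component diarylation).** What may go wrong: direct coupling of the diazonium salt with the boronic acid may outrun alkene insertion. Palladium may leave C3 by base-assisted elimination or protonation before transmetalation. The benzylic palladium may epimerise and erode the cis relationship. Reductive elimination may be slow at the crowded C3. The acid released may oligomerise the electron-rich indene.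

Fallback: it sets out from nitroalkene 3 and comes back at indane 11. Ring B enters as the Michael donor, ring C by carbonyl addition, and the cis relationship is set by ionic hydrogenation instead of by palladium.
- Michael addition of 2-[4-(benzyloxy)phenyl]acetaldehyde to 3 with the same (S)-catalyst should give (3S)-2-[4-(benzyloxy)phenyl]-3-[3,5-bis(benzyloxy)phenyl]-4-nitrobutanal F1.
- Pinnick oxidation (NaClO2, NaH2PO4, 2-methyl-2-butene) gives the corresponding nitro acid F2.
- Intramolecular Friedel–Crafts acylation ((CF3CO)2O, CH2Cl2, 0 °C) onto the same ring A carbon gives (2R,3S)-5,7-bis(benzyloxy)-2-[4-(benzyloxy)phenyl]-3-(nitromethyl)indan-1-one F3. Its ketone carbon is the future C3, and the ring B carbon, α to the ketone, settles trans to the nitromethyl group.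
- The nitro group is masked as its nitronate with LiN(SiMe3)2, and the arylcerium reagent from 1,3-bis(benzyloxy)-5-bromobenzene (n-BuLi, CeCl3, THF, −78 °C) is added to give the tertiary benzylic alcohol F4.
- Et3SiH/CF3CO2H in CH2Cl2 at −40 °C ionises F4 to the C3 cation, which should take hydride on the face opposite ring B and so give 11 with rings B and C cis.

**Step 9 (inversion of C1).** What may go wrong: incomplete facial discrimination in the protonation, or re-equilibration to the more stable trans ketone during quench, work-up or chromatography. Recovered 16 can be resubmitted.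

Fallback: it sets out from ketone 16 and comes back at target 19. C1 is set by hydrogen addition to an alkene instead of by protonation.
- The lithium enolate of 16 is selenenylated with PhSeBr on the face opposite ring B to give the α-phenylseleno ketone F5.
- Oxidation with H2O2 in CH2Cl2/pyridine at 0 °C and syn elimination towards the only syn β-hydrogen, on C2, gives the indenyl ketone [(1S)-5,7-bis(benzyloxy)-1-[3,5-bis(benzyloxy)phenyl]-2-[4-(benzyloxy)phenyl]-1H-inden-3-yl][4-(benzyloxy)phenyl]methanone F6.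
- Hydrogenation of F6 over 10% Pd/C (H2, EtOAc/MeOH) should add hydrogen to the tetrasubstituted alkene from the face opposite ring C and remove the benzyl groups in the same operation, giving all-cis 19.

**Step 3 (cyclodehydration).** What may go wrong: cationic oligomerisation of the electron-rich indene, or intermolecular Friedel–Crafts capture of the benzylic cation before it loses a proton.

Fallback: it sets out from aldehyde 5 and comes back at indene 7. Ring closure is by acylation, whose ketone product is deactivated towards further reaction.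
- Pinnick oxidation of 5 gives (3S)-3-[3,5-bis(benzyloxy)phenyl]-4-nitrobutanoic acid F7.
- Intramolecular Friedel–Crafts acylation ((CF3CO)2O, CH2Cl2, 0 °C) gives (3S)-5,7-bis(benzyloxy)-3-(nitromethyl)indan-1-one F8.
- NaBH4 in MeOH/THF at 0 °C gives indanol 6, now isolated, which is dehydrated with catalytic pyridinium p-toluenesulfonate in toluene at 60 °C to 7.

## Further compounds

F1 | step 5 | (3S)-2-[4-(benzyloxy)phenyl]-3-[3,5-bis(benzyloxy)phenyl]-4-nitrobutanal (C2 not defined) | O=CC(c1ccc(OCc2ccccc2)cc1)[C@H](C[N+](=O)[O-])c1cc(OCc2ccccc2)cc(OCc2ccccc2)c1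
F2 | step 5 | (3S)-2-[4-(benzyloxy)phenyl]-3-[3,5-bis(benzyloxy)phenyl]-4-nitrobutanoic acid (C2 not defined) | OC(=O)C(c1ccc(OCc2ccccc2)cc1)[C@H](C[N+](=O)[O-])c1cc(OCc2ccccc2)cc(OCc2ccccc2)c1
F3 | step 5 | (2R,3S)-5,7-bis(benzyloxy)-2-[4-(benzyloxy)phenyl]-3-(nitromethyl)-2,3-dihydro-1H-inden-1-one (trans) | [O-][N+](=O)C[C@@H]1c2cc(OCc3ccccc3)cc(OCc3ccccc3)c2C(=O)[C@H]1c1ccc(OCc2ccccc2)cc1
F4 | step 5 | (2R,3S)-5,7-bis(benzyloxy)-1-[3,5-bis(benzyloxy)phenyl]-2-[4-(benzyloxy)phenyl]-3-(nitromethyl)-2,3-dihydro-1H-inden-1-ol (carbinol centre not defined) | [O-][N+](=O)C[C@@H]1c2cc(OCc3ccccc3)cc(OCc3ccccc3)c2C(O)(c2cc(OCc3ccccc3)cc(OCc3ccccc3)c2)[C@H]1c1ccc(OCc2ccccc2)cc1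
F5 | step 9 | [(1S,2S,3R)-4,6-bis(benzyloxy)-3-[3,5-bis(benzyloxy)phenyl]-2-[4-(benzyloxy)phenyl]-1-(phenylselanyl)-2,3-dihydro-1H-inden-1-yl][4-(benzyloxy)phenyl]methanone (selenium trans to ring B) | O=C(c1ccc(OCc2ccccc2)cc1)[C@@]1([Se]c2ccccc2)c2cc(OCc3ccccc3)cc(OCc3ccccc3)c2[C@@H](c2cc(OCc3ccccc3)cc(OCc3ccccc3)c2)[C@H]1c1ccc(OCc2ccccc2)cc1
F6 | step 9 | [(1S)-5,7-bis(benzyloxy)-1-[3,5-bis(benzyloxy)phenyl]-2-[4-(benzyloxy)phenyl]-1H-inden-3-yl][4-(benzyloxy)phenyl]methanone | O=C(c1ccc(OCc2ccccc2)cc1)C1=C(c2ccc(OCc3ccccc3)cc2)[C@H](c2cc(OCc3ccccc3)cc(OCc3ccccc3)c2)c2c(OCc3ccccc3)cc(OCc3ccccc3)cc21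
F7 | step 3 | (3S)-3-[3,5-bis(benzyloxy)phenyl]-4-nitrobutanoic acid | OC(=O)C[C@H](C[N+](=O)[O-])c1cc(OCc2ccccc2)cc(OCc2ccccc2)c1
F8 | step 3 | (3S)-5,7-bis(benzyloxy)-3-(nitromethyl)-2,3-dihydro-1H-inden-1-one | [O-][N+](=O)C[C@@H]1c2cc(OCc3ccccc3)cc(OCc3ccccc3)c2C(=O)C1
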